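**Retrosynthetic overview**
1. Rings A and B are made together, last: an intramolecular furan–ynal Diels–Alder reaction across the tether C3–C2(=CMe2)–C1, then aromatisation. The furan oxygen becomes the C6 phenol and the ynal CHO becomes the C7 aldehyde.
2. The tether carrying C1 comes from an epimeric benzylic–allylic chloride and propiolaldehyde diethyl acetal (CuI/L*-catalysed stereoconvergent alkynylation sets C1).
3. The allylic alcohol behind that chloride comes from the benzodioxane aldehyde and a tetrasubstituted vinyllithium (built from furan and 3-methylbuta-1,2-diene).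
4. The benzodioxane aldehyde (rings C and D) comes from 2,3-dihydroxy-5-methylbenzaldehyde and an (R)-epoxy nosylate made from prenol.
5. Ring order: C is bought (4-methylcatechol), D closes in step 3, B and A close together in step 8.

Conventions: C1–C7a are the indane positions of the target (C1 aryl-bearing, C2 isopropylidene-bearing, C3 CH2, C6 C–OH, C7 C–CHO). Ring A is the indane benzene ring, ring B its five-membered ring, ring C the benzodioxane benzene ring, ring D the dioxane ring. Ar = (3S)-3-(2-hydroxypropan-2-yl)-7-methyl-2,3-dihydro-1,4-benzodioxin-5-yl. L* = N-(6′-methoxycinchonan-9-yl)-2-(diphenylphosphanyl)benzamide (9-epi series, quinidine- or quinine-derived).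

In step 7 the ligand L* sets the new (S) centre of 18, with the sense chosen by which pseudo-enantiomer is used.

**Step 1**
Reactants: 1 3-methylbut-2-en-1-ol (prenol)
Product: 3 [(2R)-3,3-dimethyloxiran-2-yl]methyl 4-nitrobenzenesulfonate, via epoxy alcohol 2 (not isolated)
Conditions: Ti(OiPr)4 (5 mol%), D-(−)-DIPT (7 mol%), t-BuOOH, 4 Å MS, CH2Cl2, −20 °C; P(OMe)3; then Et3N, DMAP (cat.), 4-NsCl, −10 °C
Reagents that add atoms: tert-butyl hydroperoxide CC(C)(C)OO; 4-nitrobenzenesulfonyl chloride O=S(=O)(Cl)c1ccc(cc1)[N+](=O)[O-]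
Why: Sharpless asymmetric epoxidation with the Ti(OiPr)4/D-(−)-tartrate catalyst delivers oxygen to the face that gives the (2R)-epoxy alcohol (mirror image of the (2S) outcome of L-(+)-tartrate), and in situ nosylation traps the water-soluble epoxy alcohol without touching the stereocentre.

**Step 2**
Reactants: 4 4-methylbenzene-1,2-diol
Product: 5 2,3-dihydroxy-5-methylbenzaldehyde
Conditions: MgCl2, Et3N, (CH2O)n, MeCN, reflux; 1 M HCl
Reagents that add atoms: formaldehyde (as paraformaldehyde) C=O
Why: Casnati–Skattebøl MgCl2-mediated ortho-formylation delivers formaldehyde inside the phenoxide–MgCl chelate to the free ortho position not flanked by the methyl group, and a second formaldehyde oxidises the hydroxymethyl stage to the aldehyde.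

**Step 3**
Reactants: 5 2,3-dihydroxy-5-methylbenzaldehyde; 3 [(2R)-3,3-dimethyloxiran-2-yl]methyl 4-nitrobenzenesulfonate
Product: 7 (3S)-3-(2-hydroxypropan-2-yl)-7-methyl-2,3-dihydro-1,4-benzodioxine-5-carbaldehyde (Ar–CHO), via epoxy ether 6 (not isolated)
Conditions: NaH (2.1 equiv), DMSO, rt; 3, rt then 65 °C; H2O
Reagents that add atoms: none
Why: Williamson alkylation then intramolecular epoxide opening: in the dianion the 3-oxide (not conjugated to the aldehyde) displaces the nosylate first, and the remaining 2-phenoxide opens the epoxide 6-exo-tet at the secondary carbon with inversion, turning the (R)-epoxide into the (S)-dioxane centre and fixing which oxygen carries the CH(CMe2OH) carbon.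

**Step 4**
Reactants: 8 3-methylbuta-1,2-diene
Product: 9 1,2-dibromo-3-methylbut-2-ene
Conditions: Br2 (1.0 equiv), CH2Cl2, −78 °C to rt, 12 h
Reagents that add atoms: bromine BrBr
Why: Electrophilic bromination of the allene places bromine on the central carbon, and allylic equilibration of the first-formed tertiary bromide gives the primary 2-bromoallyl bromide with the tetrasubstituted alkene.

**Step 5**
Reactants: 10 furan; 9 1,2-dibromo-3-methylbut-2-ene
Product: 12 2-(2-bromo-3-methylbut-2-en-1-yl)furan, via furyllithium 11 (not isolated)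
Conditions: n-BuLi, THF, 0 °C; 9, −78 °C to rt
Reagents that add atoms: none
Why: Alpha-lithiation of furan and SN2 alkylation: 2-furyllithium displaces the primary allylic bromide (any tertiary allylic isomer converges by SN2′) while the vinylic C–Br bond is inert, as in the known furyllithium–prenyl bromide coupling.

**Step 6**
Reactants: 12 2-(2-bromo-3-methylbut-2-en-1-yl)furan; 7 Ar–CHO
Product: 14 (1RS)-1-Ar-2-(furan-2-ylmethyl)-3-methylbut-2-en-1-ol (1:1 epimers at the carbinol), via vinyllithium 13 (not isolated)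
Conditions: 12 (2.2 equiv), t-BuLi (4.4 equiv), Et2O, −78 °C; 7, −78 to −20 °C; H2O
Reagents that add atoms: none
Why: Bromine–lithium exchange and 1,2-addition: the tetrasubstituted vinyllithium adds to the aldehyde to form the C1–C2 bond (one equivalent is spent deprotonating the tertiary alcohol), and the unselectively formed carbinol centre is erased in step 7.

**Step 7**
Reactants: 14 (1RS)-1-Ar-2-(furan-2-ylmethyl)-3-methylbut-2-en-1-ol; 15 3,3-diethoxyprop-1-yne
Product: 18 (4S)-4-Ar-1,1-diethoxy-5-(furan-2-ylmethyl)-6-methylhept-5-en-2-yne, via allyl mesylate 16 (not isolated), via allyl chloride 17 (not isolated)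
Conditions: MsCl, LiCl, 2,4,6-collidine, DMF, 0 °C; crude chloride, then 15, CuI (10 mol%), L* (12 mol%, the pseudo-enantiomer that leads to (4S)-18), Cs2CO3, Et2O, rt
Reagents that add atoms: none
Why: Proposed new method: after Collington–Meyers chlorination, electron transfer from the acetylide L*Cu–C≡C–CH(OEt)2 (monovalent copper) to the C–Cl bond gives a planar benzylic–allylic radical and a divalent copper acetylide, and radical capture with reductive elimination from trivalent copper at the less hindered benzylic terminus forms the C1–C(sp) bond inside the chiral pocket of L*, so both epimers of 17 and any allyl-transposed chloride converge on (S)-18; the closest known reaction type is the CuI/cinchona N,N,P-ligand enantioconvergent radical Sonogashira-type C(sp3)–C(sp) coupling of racemic secondary benzylic halides with terminal alkynes.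

**Step 8**
Reactants: 18 (4S)-4-Ar-1,1-diethoxy-5-(furan-2-ylmethyl)-6-methylhept-5-en-2-yne
Product: 21 (3R)-3-Ar-5-hydroxy-2-(propan-2-ylidene)-2,3-dihydro-1H-indene-4-carbaldehyde (Diaporindene G), via ynal 19 (not isolated), via oxanorbornadiene 20 (not isolated)
Conditions: Amberlyst-15, acetone–H2O, rt; filter; PhMe, BHT, 110 °C; PPTS (cat.), 60 °C
Reagents that add atoms: water O
Why: Intramolecular Diels–Alder reaction of furan with aromatisation: hydrolysis unveils the ynal, the furan adds across the activated alkyne through the three-atom tether (pre-organised by sp2 C2) to close rings B and A together, and acid-assisted opening of the oxa-bridge at the tertiary bridgehead with loss of the C6 proton gives the phenol ortho to the aldehyde, while C1 is a spectator under these base-free conditions and keeps its configuration (the descriptor changes from S to R only through CIP priorities).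

**Compound list**
1 | 3-methylbut-2-en-1-ol (prenol) | CC(C)=CCO | starting material
2 | [(2R)-3,3-dimethyloxiran-2-yl]methanol | CC1(C)O[C@@H]1CO | intermediate
3 | [(2R)-3,3-dimethyloxiran-2-yl]methyl 4-nitrobenzenesulfonate | CC1(C)O[C@@H]1COS(=O)(=O)c1ccc(cc1)[N+](=O)[O-] | intermediate
4 | 4-methylbenzene-1,2-diol | Cc1ccc(O)c(O)c1 | starting material
5 | 2,3-dihydroxy-5-methylbenzaldehyde | Cc1cc(C=O)c(O)c(O)c1 | intermediate
6 | sodium 2-{[(2R)-3,3-dimethyloxiran-2-yl]methoxy}-6-formyl-4-methylphenolate | Cc1cc(C=O)c([O-])c(OC[C@H]2OC2(C)C)c1.[Na+] | intermediate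
7 | (3S)-3-(2-hydroxypropan-2-yl)-7-methyl-2,3-dihydro-1,4-benzodioxine-5-carbaldehyde | O=Cc1cc(C)cc2c1O[C@H](C(C)(C)O)CO2 | intermediate
8 | 3-methylbuta-1,2-diene | CC(C)=C=C | starting material
9 | 1,2-dibromo-3-methylbut-2-ene | CC(C)=C(Br)CBr | intermediate
10 | furan | c1ccoc1 | starting material
11 | furan-2-yllithium | [Li]c1ccco1 | intermediate
12 | 2-(2-bromo-3-methylbut-2-en-1-yl)furan | CC(C)=C(Br)Cc1ccco1 | intermediate
13 | [1-(furan-2-yl)-3-methylbut-2-en-2-yl]lithium | CC(C)=C([Li])Cc1ccco1 | intermediate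
14 | (1RS)-1-Ar-2-(furan-2-ylmethyl)-3-methylbut-2-en-1-ol | CC(C)=C(Cc1ccco1)C(O)c1cc(C)cc2c1O[C@H](C(C)(C)O)CO2 | intermediate
15 | 3,3-diethoxyprop-1-yne | C#CC(OCC)OCC | starting material
16 | (1RS)-1-Ar-2-(furan-2-ylmethyl)-3-methylbut-2-en-1-yl methanesulfonate | CC(C)=C(Cc1ccco1)C(OS(C)(=O)=O)c1cc(C)cc2c1O[C@H](C(C)(C)O)CO2 | intermediate
17 | 2-[(2S)-8-[(1RS)-1-chloro-2-(furan-2-ylmethyl)-3-methylbut-2-en-1-yl]-6-methyl-2,3-dihydro-1,4-benzodioxin-2-yl]propan-2-ol | CC(C)=C(Cc1ccco1)C(Cl)c1cc(C)cc2c1O[C@H](C(C)(C)O)CO2 | intermediate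
18 | 2-[(2S)-8-[(4S)-1,1-diethoxy-5-(furan-2-ylmethyl)-6-methylhept-5-en-2-yn-4-yl]-6-methyl-2,3-dihydro-1,4-benzodioxin-2-yl]propan-2-ol | CCOC(OCC)C#C[C@@H](C(=C(C)C)Cc1ccco1)c1cc(C)cc2c1O[C@H](C(C)(C)O)CO2 | intermediate
19 | (4S)-5-(furan-2-ylmethyl)-4-[(3S)-3-(2-hydroxypropan-2-yl)-7-methyl-2,3-dihydro-1,4-benzodioxin-5-yl]-6-methylhept-5-en-2-ynal | O=CC#C[C@@H](C(=C(C)C)Cc1ccco1)c1cc(C)cc2c1O[C@H](C(C)(C)O)CO2 | intermediate
20 | (1S)-1-Ar-2-(propan-2-ylidene)-1,2,3,6-tetrahydro-3a,6-epoxyindene-7-carbaldehyde (oxa-bridged cycloadduct, either bridge orientation) | CC(C)=C1CC23OC(C=C2)C(C=O)=C3[C@@H]1c1cc(C)cc2c1O[C@H](C(C)(C)O)CO2 | intermediate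
21 | (3R)-5-hydroxy-3-[(3S)-3-(2-hydroxypropan-2-yl)-7-methyl-2,3-dihydro-1,4-benzodioxin-5-yl]-2-(propan-2-ylidene)-2,3-dihydro-1H-indene-4-carbaldehyde (Diaporindene G) | CC(C)=C1Cc2ccc(O)c(C=O)c2[C@@H]1c1cc(C)cc2c1O[C@H](C(C)(C)O)CO2 | target

**Totals and risks**
Total step count: 8. Longest linear sequence: 5 steps (steps 1, 3, 6, 7, 8; the branches through steps 2 and 4–5 are equally long).

Step 7 is the most likely to fail: the stereoselectivity and the site of coupling on a hindered benzylic–allylic radical are untested. The fallback sets out from 17 and comes back at 18. It gives up catalyst control and uses the fixed dioxane centre for separation: ligand-free copper-acetylide allylic substitution of 17 with 15 (CuI, K2CO3, Bu4NI, DMF, rt) gives 18 and its C1 epimer F1 in roughly equal amounts. Because the (S)-dioxane centre is already in place these are diastereomers; they are separated by preparative HPLC and pure 18 rejoins the route at step 8.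

Step 8 is next: the ynal may not survive heating, or the oxa-bridge may not open cleanly. The fallback sets out from 17 and comes back at 21. It runs the same ring construction at the ester oxidation level: 17 is coupled with methyl propiolate under the CuI/L* conditions of step 7, with L* of the sense that gives the (4S)-ynoate F2. F2 is cyclised thermally (1,2-dichlorobenzene, 150 °C) or with Me2AlCl to methyl salicylate F3. LiAlH4 reduces F3 to salicyl alcohol F4, and MnO2 oxidises the benzylic alcohol to 21.

Step 6 is third: the tetrasubstituted vinyllithium is hindered and sits next to an acidic furfuryl CH2. The fallback sets out from 7 and comes back at 17. It builds the same allyl system by olefination instead of vinyl-metal addition: Horner–Wadsworth–Emmons reaction of 7 with phosphonate F5 (from triethyl phosphonoacetate, NaH and furfuryl bromide) gives enoate F6. Excess MeMgBr converts the ester into tertiary allylic alcohol F7, the allylic isomer of 14. HCl in Et2O at −30 °C ionises F7 to the same allyl chloride 17.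

**Further compounds**
F1 | step 7 | 2-[(2S)-8-[(4R)-1,1-diethoxy-5-(furan-2-ylmethyl)-6-methylhept-5-en-2-yn-4-yl]-6-methyl-2,3-dihydro-1,4-benzodioxin-2-yl]propan-2-ol | CCOC(OCC)C#C[C@H](C(=C(C)C)Cc1ccco1)c1cc(C)cc2c1O[C@H](C(C)(C)O)CO2
F2 | step 8 | methyl (4S)-5-(furan-2-ylmethyl)-4-[(3S)-3-(2-hydroxypropan-2-yl)-7-methyl-2,3-dihydro-1,4-benzodioxin-5-yl]-6-methylhept-5-en-2-ynoate | COC(=O)C#C[C@@H](C(=C(C)C)Cc1ccco1)c1cc(C)cc2c1O[C@H](C(C)(C)O)CO2
F3 | step 8 | methyl (3R)-5-hydroxy-3-[(3S)-3-(2-hydroxypropan-2-yl)-7-methyl-2,3-dihydro-1,4-benzodioxin-5-yl]-2-(propan-2-ylidene)-2,3-dihydro-1H-indene-4-carboxylate | CC(C)=C1Cc2ccc(O)c(C(=O)OC)c2[C@@H]1c1cc(C)cc2c1O[C@H](C(C)(C)O)CO2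
F4 | step 8 | (3R)-4-(hydroxymethyl)-3-[(3S)-3-(2-hydroxypropan-2-yl)-7-methyl-2,3-dihydro-1,4-benzodioxin-5-yl]-2-(propan-2-ylidene)-2,3-dihydro-1H-inden-5-ol | CC(C)=C1Cc2ccc(O)c(CO)c2[C@@H]1c1cc(C)cc2c1O[C@H](C(C)(C)O)CO2
F5 | step 6 | ethyl 2-(diethoxyphosphoryl)-3-(furan-2-yl)propanoate | CCOC(=O)C(Cc1ccco1)P(=O)(OCC)OCC
F6 | step 6 | ethyl 2-(furan-2-ylmethyl)-3-[(3S)-3-(2-hydroxypropan-2-yl)-7-methyl-2,3-dihydro-1,4-benzodioxin-5-yl]prop-2-enoate (E/Z mixture) | CCOC(=O)C(Cc1ccco1)=Cc1cc(C)cc2c1O[C@H](C(C)(C)O)CO2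
F7 | step 6 | 2-[(2S)-8-[2-(furan-2-ylmethyl)-3-hydroxy-3-methylbut-1-en-1-yl]-6-methyl-2,3-dihydro-1,4-benzodioxin-2-yl]propan-2-ol (E/Z mixture) | CC(C)(O)C(Cc1ccco1)=Cc1cc(C)cc2c1O[C@H](C(C)(C)O)CO2
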